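Assumption: the target is exactly the stereoisomer in the given SMILES, i.e. (2R,3S)-2-{[4-hydroxy-3-(3-methylbut-2-en-1-yl)phenyl]methyl}-3-(4-hydroxyphenyl)-4-methoxy-4-oxobutanoic acid. The organocatalyst and allyltributylstannane are bought.

## Retrosynthetic overview

1. Target 19 ⇐ fluoride removal of two aryl silyl ethers and a 2-(trimethylsilyl)ethyl ester from 18; prenyl ⇐ allyl (cross-metathesis) ⇐ aryl bromide (Stille), introduced only after the nitrite step.
2. Methyl ester carbon ⇐ CH2NO2 (nitrite-mediated oxidative Nef-type conversion); free acid carbon ⇐ CHO (Pinnick oxidation), kept masked as the silylethyl ester.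
3. Key disconnection, the central CH–CH bond: intermolecular enamine-catalysed Michael addition of 3-arylpropanal 10 to (E)-nitrostyrene 5, which sets both stereocentres (syn).
4. 5 ⇐ 4-hydroxybenzaldehyde + nitromethane (Henry); 10 ⇐ methyl 3-(4-hydroxyphenyl)propanoate (ortho-bromination, silylation, reduction, oxidation).
5. No ring is built: ring A (4-hydroxyphenyl) and ring B (the phenol that ends up prenylated) come intact from the starting materials.

## Route

Step 1
Reactants: 1 4-hydroxybenzaldehyde; 2 nitromethane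
Product: 4 4-[(E)-2-nitroethenyl]phenol, via nitroaldol adduct 3 (not isolated)
Conditions: MeNO2 (5 equiv), NH4OAc (0.5 equiv), AcOH, 100 °C, 4 h
Reagents that add atoms: none
Why: Henry (nitroaldol) addition followed by acid-promoted dehydration gives the conjugated nitroalkene as the thermodynamically favoured E isomer.

Step 2
Reactants: 4 4-[(E)-2-nitroethenyl]phenol
Product: 5 triisopropyl{4-[(E)-2-nitroethenyl]phenoxy}silane
Conditions: TIPSOTf (1.1 equiv), 2,6-lutidine (1.5 equiv), CH2Cl2, 0 °C → rt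
Reagents that add atoms: triisopropylsilyl trifluoromethanesulfonate CC(C)[Si](OS(=O)(=O)C(F)(F)F)(C(C)C)C(C)C
Why: O-silylation of the phenol with a silyl triflate and a hindered base that cannot add to the nitroalkene gives a robust aryl silyl ether.

Step 3
Reactants: 6 methyl 3-(4-hydroxyphenyl)propanoate
Product: 7 methyl 3-(3-bromo-4-hydroxyphenyl)propanoate
Conditions: NBS (1.0 equiv), p-TsOH·H2O (10 mol%), MeOH, rt, 30 min
Reagents that add atoms: N-bromosuccinimide O=C1CCC(=O)N1Br
Why: Electrophilic aromatic bromination goes ortho to the hydroxyl because the para position is blocked, and the first bromine deactivates the ring toward a second.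

Step 4
Reactants: 7 methyl 3-(3-bromo-4-hydroxyphenyl)propanoate
Product: 8 methyl 3-{3-bromo-4-[(triisopropylsilyl)oxy]phenyl}propanoate
Conditions: TIPSCl (1.3 equiv), imidazole (2.5 equiv), DMF, rt → 40 °C
Reagents that add atoms: chlorotriisopropylsilane CC(C)[Si](Cl)(C(C)C)C(C)C
Why: Imidazole-promoted O-silylation of the phenol gives the same robust protecting group as on ring A, so both come off together at the end.

Step 5
Reactants: 8 methyl 3-{3-bromo-4-[(triisopropylsilyl)oxy]phenyl}propanoate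
Product: 9 3-{3-bromo-4-[(triisopropylsilyl)oxy]phenyl}propan-1-ol
Conditions: i-Bu2AlH (2.5 equiv), CH2Cl2, −78 → 0 °C; aq. potassium sodium tartrate (KNaC4H4O6)
Reagents that add atoms: none
Why: Hydride reduction of the ester fully to the primary alcohol avoids the over-reduction problem of a partial reduction and leaves the aryl bromide and silyl ether untouched.

Step 6
Reactants: 9 3-{3-bromo-4-[(triisopropylsilyl)oxy]phenyl}propan-1-ol
Product: 10 3-{3-bromo-4-[(triisopropylsilyl)oxy]phenyl}propanal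
Conditions: TEMPO (10 mol%), PhI(OAc)2 (1.1 equiv), CH2Cl2, rt
Reagents that add atoms: none
Why: Oxoammonium (TEMPO) oxidation stops cleanly at the aldehyde under near-neutral conditions.

Step 7
Reactants: 10 3-{3-bromo-4-[(triisopropylsilyl)oxy]phenyl}propanal (1.5 equiv); 5 triisopropyl{4-[(E)-2-nitroethenyl]phenoxy}silane (1.0 equiv)
Product: 11 (2R,3S)-2-({3-bromo-4-[(triisopropylsilyl)oxy]phenyl}methyl)-4-nitro-3-{4-[(triisopropylsilyl)oxy]phenyl}butanal
Conditions: (S)-2-[diphenyl(trimethylsilyloxy)methyl]pyrrolidine (10 mol%), 4-nitrophenol (10 mol%), toluene, 0 °C → rt, 24 h; rapid silica filtration, used at once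
Reagents that add atoms: none
Why: In this enamine-catalysed asymmetric Michael addition (Hayashi–Jørgensen catalyst) the bulky diphenyl(silyloxy)methyl group shields one face of the anti (E)-enamine and the (E)-nitroalkene adds to the other face through an acyclic synclinal transition state with the nitro group over the enamine nitrogen, which sets the aldehyde α-carbon as R and the benzylic carbon as S (syn).

Step 8
Reactants: 11 (2R,3S)-2-({3-bromo-4-[(triisopropylsilyl)oxy]phenyl}methyl)-4-nitro-3-{4-[(triisopropylsilyl)oxy]phenyl}butanal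
Product: 12 (2R,3S)-2-({3-bromo-4-[(triisopropylsilyl)oxy]phenyl}methyl)-4-nitro-3-{4-[(triisopropylsilyl)oxy]phenyl}butanoic acid
Conditions: NaClO2 (3 equiv), NaH2PO4 (3 equiv), 2-methylbut-2-ene (10 equiv), t-BuOH/THF/H2O, 0 °C → rt
Reagents that add atoms: sodium chlorite [Na+].[O-]Cl=O
Why: Pinnick oxidation in a weakly acidic buffer converts the epimerisable aldehyde into the configurationally stable acid without enolisation, so the α-centre is retained.

Step 9
Reactants: 12 (2R,3S)-2-({3-bromo-4-[(triisopropylsilyl)oxy]phenyl}methyl)-4-nitro-3-{4-[(triisopropylsilyl)oxy]phenyl}butanoic acid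
Product: 13 2-(trimethylsilyl)ethyl (2R,3S)-2-({3-bromo-4-[(triisopropylsilyl)oxy]phenyl}methyl)-4-nitro-3-{4-[(triisopropylsilyl)oxy]phenyl}butanoate
Conditions: 2-(trimethylsilyl)ethanol (1.5 equiv), PPh3 (1.3 equiv), DIAD (1.3 equiv), THF, 0 °C → rt; chromatography removes the minor anti diastereomer
Reagents that add atoms: 2-(trimethylsilyl)ethanol OCC[Si](C)(C)C
Why: Mitsunobu esterification activates the alcohol and not the acid, so the α-stereocentre cannot epimerise through an activated acyl species, and the much less acidic nitroalkane does not compete.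

Step 10
Reactants: 13 2-(trimethylsilyl)ethyl (2R,3S)-2-({3-bromo-4-[(triisopropylsilyl)oxy]phenyl}methyl)-4-nitro-3-{4-[(triisopropylsilyl)oxy]phenyl}butanoate
Product: 15 (2S,3R)-3-({3-bromo-4-[(triisopropylsilyl)oxy]phenyl}methyl)-4-oxo-2-{4-[(triisopropylsilyl)oxy]phenyl}-4-[2-(trimethylsilyl)ethoxy]butanoic acid, via nitrolic acid 14 (not isolated)
Conditions: NaNO2 (3 equiv), AcOH (10 equiv), DMSO, 35 °C, 12 h
Reagents that add atoms: sodium nitrite [Na+].[O-]N=O
Why: In this nitrite-mediated oxidative Nef-type conversion, nitrosation of the primary nitro group gives a nitrolic acid that collapses to the carboxylic acid without passing through an enolisable aldehyde, so the benzylic stereocentre is retained.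

Step 11
Reactants: 15 (2S,3R)-3-({3-bromo-4-[(triisopropylsilyl)oxy]phenyl}methyl)-4-oxo-2-{4-[(triisopropylsilyl)oxy]phenyl}-4-[2-(trimethylsilyl)ethoxy]butanoic acid
Product: 16 1-methyl 4-[2-(trimethylsilyl)ethyl] (2S,3R)-3-({3-bromo-4-[(triisopropylsilyl)oxy]phenyl}methyl)-2-{4-[(triisopropylsilyl)oxy]phenyl}butanedioate
Conditions: TMSCHN2 (1.5 equiv), toluene/MeOH 4:1, 0 °C → rt
Reagents that add atoms: trimethylsilyldiazomethane C[Si](C)(C)C=[N+]=[N-]
Why: Methyl esterification by O-alkylation of the acid with the diazoalkane is base-free and therefore does not epimerise the α-aryl centre.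

Step 12
Reactants: 16 1-methyl 4-[2-(trimethylsilyl)ethyl] (2S,3R)-3-({3-bromo-4-[(triisopropylsilyl)oxy]phenyl}methyl)-2-{4-[(triisopropylsilyl)oxy]phenyl}butanedioate
Product: 17 1-methyl 4-[2-(trimethylsilyl)ethyl] (2S,3R)-3-({3-(prop-2-en-1-yl)-4-[(triisopropylsilyl)oxy]phenyl}methyl)-2-{4-[(triisopropylsilyl)oxy]phenyl}butanedioate
Conditions: allyltributylstannane (1.5 equiv), Pd(PPh3)4 (5 mol%), DMF, 90 °C
Reagents that add atoms: allyltributylstannane C=CC[Sn](CCCC)(CCCC)CCCC
Why: Stille cross-coupling (oxidative addition of zerovalent palladium into the aryl bromide, transmetalation, reductive elimination) runs under neutral conditions that spare the esters, the silyl ethers and both stereocentres, and an allyl group has no regiochemical ambiguity.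

Step 13
Reactants: 17 1-methyl 4-[2-(trimethylsilyl)ethyl] (2S,3R)-3-({3-(prop-2-en-1-yl)-4-[(triisopropylsilyl)oxy]phenyl}methyl)-2-{4-[(triisopropylsilyl)oxy]phenyl}butanedioate
Product: 18 1-methyl 4-[2-(trimethylsilyl)ethyl] (2S,3R)-3-({3-(3-methylbut-2-en-1-yl)-4-[(triisopropylsilyl)oxy]phenyl}methyl)-2-{4-[(triisopropylsilyl)oxy]phenyl}butanedioate
Conditions: second-generation Grubbs catalyst RuCl2(=CHPh)(H2IMes)(PCy3) (5 mol%), 2-methylbut-2-ene/CH2Cl2 1:1, 40 °C, sealed tube
Reagents that add atoms: 2-methylbut-2-ene CC=C(C)C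
Why: Olefin cross-metathesis with a large excess of 2-methylbut-2-ene exchanges the terminal =CH2 for =C(CH3)2, driven by loss of propene, and does not touch the stereocentres.

Step 14
Reactants: 18 1-methyl 4-[2-(trimethylsilyl)ethyl] (2S,3R)-3-({3-(3-methylbut-2-en-1-yl)-4-[(triisopropylsilyl)oxy]phenyl}methyl)-2-{4-[(triisopropylsilyl)oxy]phenyl}butanedioate
Product: 19 Asperteretal G1, (2R,3S)-2-{[4-hydroxy-3-(3-methylbut-2-en-1-yl)phenyl]methyl}-3-(4-hydroxyphenyl)-4-methoxy-4-oxobutanoic acid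
Conditions: Bu4NF (4 equiv), THF, 0 °C → rt; then AcOH (4 equiv), pH 4 aqueous work-up
Reagents that add atoms: none
Why: Fluoride cleaves both aryl Si–O bonds and fragments the 2-(trimethylsilyl)ethyl ester to ethene and the carboxylate, while the methyl ester and the prenyl alkene are inert and the phenoxide formed first on ring A lowers the acidity of the benzylic α-proton.

## Compound list

1 | 4-hydroxybenzaldehyde | O=Cc1ccc(O)cc1 | starting material
2 | nitromethane | C[N+](=O)[O-] | starting material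
3 | 1-(4-hydroxyphenyl)-2-nitroethan-1-ol (racemic nitroaldol adduct, not isolated) | OC(C[N+](=O)[O-])c1ccc(O)cc1 | intermediate
4 | 4-[(E)-2-nitroethenyl]phenol | Oc1ccc(/C=C/[N+](=O)[O-])cc1 | intermediate
5 | triisopropyl{4-[(E)-2-nitroethenyl]phenoxy}silane | CC(C)[Si](Oc1ccc(/C=C/[N+](=O)[O-])cc1)(C(C)C)C(C)C | intermediate
6 | methyl 3-(4-hydroxyphenyl)propanoate | COC(=O)CCc1ccc(O)cc1 | starting material
7 | methyl 3-(3-bromo-4-hydroxyphenyl)propanoate | COC(=O)CCc1ccc(O)c(Br)c1 | intermediate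
8 | methyl 3-{3-bromo-4-[(triisopropylsilyl)oxy]phenyl}propanoate | COC(=O)CCc1ccc(O[Si](C(C)C)(C(C)C)C(C)C)c(Br)c1 | intermediate
9 | 3-{3-bromo-4-[(triisopropylsilyl)oxy]phenyl}propan-1-ol | OCCCc1ccc(O[Si](C(C)C)(C(C)C)C(C)C)c(Br)c1 | intermediate
10 | 3-{3-bromo-4-[(triisopropylsilyl)oxy]phenyl}propanal | O=CCCc1ccc(O[Si](C(C)C)(C(C)C)C(C)C)c(Br)c1 | intermediate
11 | (2R,3S)-2-({3-bromo-4-[(triisopropylsilyl)oxy]phenyl}methyl)-4-nitro-3-{4-[(triisopropylsilyl)oxy]phenyl}butanal | O=[N+]([O-])C[C@H](c1ccc(O[Si](C(C)C)(C(C)C)C(C)C)cc1)[C@@H](Cc1ccc(O[Si](C(C)C)(C(C)C)C(C)C)c(Br)c1)C=O | intermediate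
12 | (2R,3S)-2-({3-bromo-4-[(triisopropylsilyl)oxy]phenyl}methyl)-4-nitro-3-{4-[(triisopropylsilyl)oxy]phenyl}butanoic acid | O=[N+]([O-])C[C@H](c1ccc(O[Si](C(C)C)(C(C)C)C(C)C)cc1)[C@@H](Cc1ccc(O[Si](C(C)C)(C(C)C)C(C)C)c(Br)c1)C(=O)O | intermediate
13 | 2-(trimethylsilyl)ethyl (2R,3S)-2-({3-bromo-4-[(triisopropylsilyl)oxy]phenyl}methyl)-4-nitro-3-{4-[(triisopropylsilyl)oxy]phenyl}butanoate | O=[N+]([O-])C[C@H](c1ccc(O[Si](C(C)C)(C(C)C)C(C)C)cc1)[C@@H](Cc1ccc(O[Si](C(C)C)(C(C)C)C(C)C)c(Br)c1)C(=O)OCC[Si](C)(C)C | intermediate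
14 | 2-(trimethylsilyl)ethyl (2R,3S)-2-({3-bromo-4-[(triisopropylsilyl)oxy]phenyl}methyl)-4-(hydroxyimino)-4-nitro-3-{4-[(triisopropylsilyl)oxy]phenyl}butanoate (nitrolic acid, not isolated) | ON=C([N+](=O)[O-])[C@H](c1ccc(O[Si](C(C)C)(C(C)C)C(C)C)cc1)[C@@H](Cc1ccc(O[Si](C(C)C)(C(C)C)C(C)C)c(Br)c1)C(=O)OCC[Si](C)(C)C | intermediate
15 | (2S,3R)-3-({3-bromo-4-[(triisopropylsilyl)oxy]phenyl}methyl)-4-oxo-2-{4-[(triisopropylsilyl)oxy]phenyl}-4-[2-(trimethylsilyl)ethoxy]butanoic acid | OC(=O)[C@H](c1ccc(O[Si](C(C)C)(C(C)C)C(C)C)cc1)[C@@H](Cc1ccc(O[Si](C(C)C)(C(C)C)C(C)C)c(Br)c1)C(=O)OCC[Si](C)(C)C | intermediate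
16 | 1-methyl 4-[2-(trimethylsilyl)ethyl] (2S,3R)-3-({3-bromo-4-[(triisopropylsilyl)oxy]phenyl}methyl)-2-{4-[(triisopropylsilyl)oxy]phenyl}butanedioate | COC(=O)[C@H](c1ccc(O[Si](C(C)C)(C(C)C)C(C)C)cc1)[C@@H](Cc1ccc(O[Si](C(C)C)(C(C)C)C(C)C)c(Br)c1)C(=O)OCC[Si](C)(C)C | intermediate
17 | 1-methyl 4-[2-(trimethylsilyl)ethyl] (2S,3R)-3-({3-(prop-2-en-1-yl)-4-[(triisopropylsilyl)oxy]phenyl}methyl)-2-{4-[(triisopropylsilyl)oxy]phenyl}butanedioate | COC(=O)[C@H](c1ccc(O[Si](C(C)C)(C(C)C)C(C)C)cc1)[C@@H](Cc1ccc(O[Si](C(C)C)(C(C)C)C(C)C)c(CC=C)c1)C(=O)OCC[Si](C)(C)C | intermediate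
18 | 1-methyl 4-[2-(trimethylsilyl)ethyl] (2S,3R)-3-({3-(3-methylbut-2-en-1-yl)-4-[(triisopropylsilyl)oxy]phenyl}methyl)-2-{4-[(triisopropylsilyl)oxy]phenyl}butanedioate | COC(=O)[C@H](c1ccc(O[Si](C(C)C)(C(C)C)C(C)C)cc1)[C@@H](Cc1ccc(O[Si](C(C)C)(C(C)C)C(C)C)c(CC=C(C)C)c1)C(=O)OCC[Si](C)(C)C | intermediate
19 | Asperteretal G1, (2R,3S)-2-{[4-hydroxy-3-(3-methylbut-2-en-1-yl)phenyl]methyl}-3-(4-hydroxyphenyl)-4-methoxy-4-oxobutanoic acid | COC(=O)[C@H](c1ccc(O)cc1)[C@@H](Cc1ccc(O)c(CC=C(C)C)c1)C(=O)O | target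

## Step count and risk

Total step count: 14 (steps 1–2 make the nitroalkene 5, steps 3–6 make the aldehyde 10, steps 7–14 are the joint sequence).
Longest linear sequence: 12 steps (from 6 through steps 3–14 to 19).

The three steps most likely to fail:

Step 10 (nitro group to carboxylic acid). The risks are low conversion, some loss of an aryl silyl ether followed by ring nitrosation, or erosion at the benzylic centre. The fallback sets out from 13 and changes the oxidation to a two-stage sequence through the aldehyde. The nitro compound is deprotonated with t-BuOK (1.0 equiv, THF, −78 °C) and oxidised with dimethyldioxirane in acetone (oxidative Nef reaction), which gives 2-(trimethylsilyl)ethyl (2R,3S)-2-({3-bromo-4-[(triisopropylsilyl)oxy]phenyl}methyl)-4-oxo-3-{4-[(triisopropylsilyl)oxy]phenyl}butanoate F1. This α-aryl aldehyde is not purified but oxidised at once with NaClO2, NaH2PO4 and 2-methylbut-2-ene in t-BuOH/H2O at 0 °C, and the route is rejoined at 15.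

Step 13 (cross-metathesis to the prenyl group). The risks are incomplete conversion and isomerisation of the allylarene to the propenylarene by ruthenium hydride species on a late intermediate. The fallback sets out from 16 and transfers the whole prenyl group in one Stille coupling with tributyl(3-methylbut-2-en-1-yl)stannane (Pd(PPh3)4, DMF, 90–100 °C), which favours the linear prenyl isomer, and comes back to the route at 18. It makes no compound outside the list (entry none F0).

Step 14 (global fluoride deprotection). The risks are base-induced epimerisation of the α-aryl ester centre or loss of the methyl ester under Bu4NF. The fallback sets out from 17 and removes the silylethyl ester with acid while the side chain is still an acid-stable allyl group. CF3CO2H/CH2Cl2 (0 °C → rt) cleaves only that ester and gives (2R,3S)-4-methoxy-4-oxo-2-({3-(prop-2-en-1-yl)-4-[(triisopropylsilyl)oxy]phenyl}methyl)-3-{4-[(triisopropylsilyl)oxy]phenyl}butanoic acid F2. Cross-metathesis with 2-methylbut-2-ene (second-generation Grubbs catalyst, which tolerates the free acid) gives (2R,3S)-4-methoxy-2-({3-(3-methylbut-2-en-1-yl)-4-[(triisopropylsilyl)oxy]phenyl}methyl)-4-oxo-3-{4-[(triisopropylsilyl)oxy]phenyl}butanoic acid F3. HF·pyridine in THF/pyridine (0 °C → rt) then removes the two aryl silyl ethers under weakly acidic, non-basic conditions and delivers 19.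

Further compounds
F1 | step 10 | 2-(trimethylsilyl)ethyl (2R,3S)-2-({3-bromo-4-[(triisopropylsilyl)oxy]phenyl}methyl)-4-oxo-3-{4-[(triisopropylsilyl)oxy]phenyl}butanoate | O=C[C@H](c1ccc(O[Si](C(C)C)(C(C)C)C(C)C)cc1)[C@@H](Cc1ccc(O[Si](C(C)C)(C(C)C)C(C)C)c(Br)c1)C(=O)OCC[Si](C)(C)C
F0 | step 13 | none | none
F2 | step 14 | (2R,3S)-4-methoxy-4-oxo-2-({3-(prop-2-en-1-yl)-4-[(triisopropylsilyl)oxy]phenyl}methyl)-3-{4-[(triisopropylsilyl)oxy]phenyl}butanoic acid | COC(=O)[C@H](c1ccc(O[Si](C(C)C)(C(C)C)C(C)C)cc1)[C@@H](Cc1ccc(O[Si](C(C)C)(C(C)C)C(C)C)c(CC=C)c1)C(=O)O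
F3 | step 14 | (2R,3S)-4-methoxy-2-({3-(3-methylbut-2-en-1-yl)-4-[(triisopropylsilyl)oxy]phenyl}methyl)-4-oxo-3-{4-[(triisopropylsilyl)oxy]phenyl}butanoic acid | COC(=O)[C@H](c1ccc(O[Si](C(C)C)(C(C)C)C(C)C)cc1)[C@@H](Cc1ccc(O[Si](C(C)C)(C(C)C)C(C)C)c(CC=C(C)C)c1)C(=O)O
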